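**Retrosynthetic overview**

1. Atom labels, kept for all intermediates: ring C1 (stereocentre), C2, C3=C4(CH2OH), C5, C6, C7=C8(CH3), C9, C10, C11=C12(CH3), C13, C14; C15(=C16H2) on C1 carries the 4-methylpent-3-enyl chain. The strategy rests on the array C16=C15–C1–C14: with a carboxyl on ring carbon C14 it is a pent-4-enoic acid, the product of an ester-enolate Claisen shift.
2. Key disconnection: C1–C14 (with C15=C16) by [3,3] shift of the chiral boron enolate of the achiral 18-membered allylic lactone 24 (ester between C16–O and the C14 carboxyl, E C1=C15). The carboxyl is then removed by Barton decarboxylation and the silyl ether cleaved.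
3. Ring order: the 18-membered lactone is closed first (Yamaguchi), then contracted to the 14-membered carbocycle, the only ring of the target.
4. Seco acid 22: the side chain is put on C15 by Negishi coupling of a C15 iodide, which comes from hydroxyl-directed trans-hydrostannation of the C1≡C15 alkynol. C1–C2 comes from copper-catalysed coupling of the C2 allylic bromide with propargyl alcohol.
5. C4–C5 comes from B-alkyl Suzuki coupling of the butynediol-derived Z C4 iodide with the 9-BBN adduct of diene ester 7. Ester 7 is made from neryl acetate (allylic oxidation at C13, acetate-enolate alkylation, oxidation, methylenation).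

Key step: step 17

Assumption: the (S,S)-diazaborolidine is written as the controller that leads to the (1S,14S)-acid 27 (C1 of the target R). This sense is taken by analogy with open-chain allyl esters and is to be checked on 27; the (R,R)-reagent, made the same way, is used if the lactone shows the opposite sense.

**Route**

Step 1
Reactants: 1 neryl acetate
Product: 2 (2Z,6E)-8-hydroxy-3,7-dimethylocta-2,6-dien-1-yl acetate
Conditions: SeO2 (cat.), t-BuOOH, salicylic acid (cat.), CH2Cl2, rt
Reagents that add atoms: tert-butyl hydroperoxide, CC(C)(C)OO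
Why: Riley-type allylic oxidation (ene reaction, then [2,3] shift) should attack the E-methyl of the electron-rich C11=C12 alkene and leave the acetate-deactivated C7=C8 alkene alone, giving the C13 alcohol with C11=C12 E.

Step 2
Reactants: 2 (2Z,6E)-8-hydroxy-3,7-dimethylocta-2,6-dien-1-yl acetate
Product: 3 (2Z,6E)-8-bromo-3,7-dimethylocta-2,6-dien-1-yl acetate
Conditions: CBr4, PPh3, CH2Cl2, 0 °C
Reagents that add atoms: tetrabromomethane, BrC(Br)(Br)Br
Why: Appel bromination of a primary allylic alcohol at low temperature is an SN2 displacement at C13 that should keep the position and geometry of the alkene.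

Step 3
Reactants: 3 (2Z,6E)-8-bromo-3,7-dimethylocta-2,6-dien-1-yl acetate
Product: 4 methyl (4E,8Z)-10-acetoxy-4,8-dimethyldeca-4,8-dienoate
Conditions: MeOAc, LiN(i-Pr)2, THF, −78 °C; CuI; then 3, −78 to −30 °C
Reagents that add atoms: methyl acetate, COC(C)=O
Why: Alkylation of the copper ester enolate (lithium enolate of methyl acetate with CuI) by a primary allylic bromide is an SN2 coupling at C13 that forms C13–C14 without allylic shift and is soft enough to spare the acetate.

Step 4
Reactants: 4 methyl (4E,8Z)-10-acetoxy-4,8-dimethyldeca-4,8-dienoate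
Product: 5 methyl (4E,8Z)-10-hydroxy-4,8-dimethyldeca-4,8-dienoate
Conditions: K2CO3 (cat.), MeOH, rt
Reagents that add atoms: none
Why: Base-catalysed transesterification with methanol removes the acetate, while the methyl ester is degenerate under these conditions.

Step 5
Reactants: 5 methyl (4E,8Z)-10-hydroxy-4,8-dimethyldeca-4,8-dienoate
Product: 6 methyl (4E,8Z)-4,8-dimethyl-10-oxodeca-4,8-dienoate
Conditions: TEMPO (cat.), PhI(OAc)2, CH2Cl2, 0 °C to rt
Reagents that add atoms: none
Why: Oxoammonium (TEMPO) oxidation of an allylic alcohol stops at the aldehyde under nearly neutral conditions, so the Z enal should form without Z-to-E isomerisation.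

Step 6
Reactants: 6 methyl (4E,8Z)-4,8-dimethyl-10-oxodeca-4,8-dienoate
Product: 7 methyl (4E,8Z)-4,8-dimethylundeca-4,8,10-trienoate
Conditions: Ph3PCH3Br, KN(SiMe3)2, THF, −78 to 0 °C
Reagents that add atoms: methyltriphenylphosphonium bromide, C[P+](c1ccccc1)(c1ccccc1)c1ccccc1.[Br-]
Why: Wittig methylenation at low temperature takes the aldehyde much faster than the methyl ester and adds C5 as the terminal carbon of a diene, with the Z C7=C8 bond kept.

Step 7
Reactants: 8 but-2-yne-1,4-diol
Product: 9 4-[(tert-butyldimethylsilyl)oxy]but-2-yn-1-ol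
Conditions: NaH (1 equiv), THF, 0 °C; t-BuMe2SiCl, rt
Reagents that add atoms: tert-butyldimethylsilyl chloride, CC(C)(C)[Si](C)(C)Cl
Why: Monosilylation of a symmetrical diol through its sparingly soluble monosodium alkoxide should give the mono-silyl ether.

Step 8
Reactants: 9 4-[(tert-butyldimethylsilyl)oxy]but-2-yn-1-ol
Product: 11 (Z)-4-[(tert-butyldimethylsilyl)oxy]-3-iodobut-2-en-1-ol, via cyclic alkenylaluminate 10 (not isolated)
Conditions: NaAlH2(OCH2CH2OCH3)2, THF, 0 °C to rt; then I2, −78 to 0 °C
Reagents that add atoms: iodine, II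
Why: Alkoxide-directed trans-hydroalumination of the propargylic alcohol puts hydride on C3 and aluminium on C4 within a five-membered aluminate (aluminium cis to C2), and iodinolysis with retention gives the iodide with iodine on C4 cis to C2.

Step 9
Reactants: 7 methyl (4E,8Z)-4,8-dimethylundeca-4,8,10-trienoate; 11 (Z)-4-[(tert-butyldimethylsilyl)oxy]-3-iodobut-2-en-1-ol
Product: 13 methyl (4E,8Z,12E)-12-[(tert-butyldimethylsilyloxy)methyl]-14-hydroxy-4,8-dimethyltetradeca-4,8,12-trienoate, via B-alkyl-9-BBN 12 (not isolated)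
Conditions: 9-BBN, THF, 0 °C to rt; then 11, PdCl2(dppf) (cat.), AsPh3 (cat.), K3PO4 (aq), DMF, rt
Reagents that add atoms: none
Why: 9-BBN adds anti-Markovnikov to the terminal vinyl of the diene only (boron on C5), and B-alkyl Suzuki–Miyaura coupling with the alkenyl iodide proceeds with retention, forming C4–C5 with C5 cis to C2.

Step 10
Reactants: 13 methyl (4E,8Z,12E)-12-[(tert-butyldimethylsilyloxy)methyl]-14-hydroxy-4,8-dimethyltetradeca-4,8,12-trienoate
Product: 14 methyl (4E,8Z,12E)-14-bromo-12-[(tert-butyldimethylsilyloxy)methyl]-4,8-dimethyltetradeca-4,8,12-trienoate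
Conditions: CBr4, PPh3, 2,6-lutidine, CH2Cl2, −20 °C
Reagents that add atoms: tetrabromomethane, BrC(Br)(Br)Br
Why: Appel bromination buffered with lutidine converts the primary allylic alcohol at C2 into the bromide by SN2 and should leave the silyl ether and the alkene geometry unchanged.

Step 11
Reactants: 14 methyl (4E,8Z,12E)-14-bromo-12-[(tert-butyldimethylsilyloxy)methyl]-4,8-dimethyltetradeca-4,8,12-trienoate; 15 prop-2-yn-1-ol
Product: 16 methyl (4E,8Z,12E)-12-[(tert-butyldimethylsilyloxy)methyl]-17-hydroxy-4,8-dimethylheptadeca-4,8,12-trien-15-ynoate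
Conditions: CuI (cat.), K2CO3, Bu4NI (cat.), DMF, rt
Reagents that add atoms: none
Why: Copper-acetylide alkylation of a primary allylic bromide forms C1–C2 at the unhindered terminus (SN2′ attack would need a quaternary centre at C4) and gives the skipped enyne with the propargylic hydroxyl free.

Step 12
Reactants: 16 methyl (4E,8Z,12E)-12-[(tert-butyldimethylsilyloxy)methyl]-17-hydroxy-4,8-dimethylheptadeca-4,8,12-trien-15-ynoate
Product: 17 methyl (4E,8Z,12E,15Z)-12-[(tert-butyldimethylsilyloxy)methyl]-17-hydroxy-4,8-dimethyl-16-(tributylstannyl)heptadeca-4,8,12,15-tetraenoate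
Conditions: Bu3SnH (slow addition), [(C5Me5)RuCl]4 (cat.), CH2Cl2, rt
Reagents that add atoms: tributyltin hydride, CCCC[SnH](CCCC)CCCC
Why: Ruthenium-catalysed trans-hydrostannation of a propargylic alcohol is steered by the free hydroxyl to put tin on the proximal carbon C15 and hydrogen on C1 anti to it, so tin ends cis to C2; isolated alkenes and the ester are not touched.

Step 13
Reactants: 17 methyl (4E,8Z,12E,15Z)-12-[(tert-butyldimethylsilyloxy)methyl]-17-hydroxy-4,8-dimethyl-16-(tributylstannyl)heptadeca-4,8,12,15-tetraenoate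
Product: 18 methyl (4E,8Z,12E,15Z)-12-[(tert-butyldimethylsilyloxy)methyl]-17-hydroxy-16-iodo-4,8-dimethylheptadeca-4,8,12,15-tetraenoate
Conditions: I2, CH2Cl2, 0 °C
Reagents that add atoms: iodine, II
Why: Iododestannylation is an ipso substitution with retention and is much faster than any reaction of iodine with the trisubstituted alkenes.

Step 14
Reactants: 18 methyl (4E,8Z,12E,15Z)-12-[(tert-butyldimethylsilyloxy)methyl]-17-hydroxy-16-iodo-4,8-dimethylheptadeca-4,8,12,15-tetraenoate; 19 5-bromo-2-methylpent-2-ene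
Product: 21 methyl (4E,8Z,12E,15E)-12-[(tert-butyldimethylsilyloxy)methyl]-16-(hydroxymethyl)-4,8,20-trimethylhenicosa-4,8,12,15,19-pentaenoate, via alkylzinc bromide 20 (not isolated)
Conditions: 19, Zn, LiCl, THF, 50 °C; then 18, PdCl2(dppf) (cat.), THF–NMP, rt to 50 °C
Reagents that add atoms: none
Why: Zinc insertion into the primary bromide gives the alkylzinc, and Negishi sp3–sp2 coupling with the alkenyl iodide under a dppf–palladium catalyst (which holds back β-hydride elimination) proceeds with retention, giving the E C1=C15 alkene with the side chain cis to C2.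

Step 15
Reactants: 21 methyl (4E,8Z,12E,15E)-12-[(tert-butyldimethylsilyloxy)methyl]-16-(hydroxymethyl)-4,8,20-trimethylhenicosa-4,8,12,15,19-pentaenoate
Product: 22 (4E,8Z,12E,15E)-12-[(tert-butyldimethylsilyloxy)methyl]-16-(hydroxymethyl)-4,8,20-trimethylhenicosa-4,8,12,15,19-pentaenoic acid
Conditions: LiOH, THF–MeOH–H2O, rt; then aq HCl to pH 4, 0 °C
Reagents that add atoms: lithium hydroxide (its oxygen ends in the acid), [Li+].[OH-]
Why: Saponification of the unhindered methyl ester at room temperature should leave the primary silyl ether and the skipped polyene unchanged.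

Step 16
Reactants: 22 (4E,8Z,12E,15E)-12-[(tert-butyldimethylsilyloxy)methyl]-16-(hydroxymethyl)-4,8,20-trimethylhenicosa-4,8,12,15,19-pentaenoic acid
Product: 24 (5E,9Z,13E,16E)-13-[(tert-butyldimethylsilyloxy)methyl]-5,9-dimethyl-17-(4-methylpent-3-en-1-yl)oxacyclooctadeca-5,9,13,16-tetraen-2-one, via mixed anhydride 23 (not isolated)
Conditions: 2,4,6-Cl3C6H2COCl, Et3N, THF, rt; then slow addition to DMAP, toluene, 80 °C (high dilution)
Reagents that add atoms: none
Why: Yamaguchi macrolactonisation: under DMAP catalysis and high dilution the mixed trichlorobenzoic anhydride is attacked by the only free hydroxyl (primary allylic C16–OH), closing the 18-membered ring.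

Step 17
Reactants: 24 (5E,9Z,13E,16E)-13-[(tert-butyldimethylsilyloxy)methyl]-5,9-dimethyl-17-(4-methylpent-3-en-1-yl)oxacyclooctadeca-5,9,13,16-tetraen-2-one
Product: 27 (1S,14S)-4-[(tert-butyldimethylsilyloxy)methyl]-8,12-dimethyl-1-(6-methylhepta-1,5-dien-2-yl)cyclotetradeca-3,7,11-triene-14-carboxylic acid (overview numbering), via boron enolate 25 (not isolated), via boron carboxylate 26 (not isolated)
Conditions: (4S,5S)-2-bromo-1,3-bis[3,5-bis(trifluoromethyl)phenylsulfonyl]-4,5-diphenyl-1,3,2-diazaborolidine (made from N,N'-[(1S,2S)-1,2-diphenylethane-1,2-diyl]bis[3,5-bis(trifluoromethyl)benzenesulfonamide] and BBr3, CH2Cl2), 1,2,2,6,6-pentamethylpiperidine, CH2Cl2, −78 °C, then 4 °C; aqueous work-up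
Reagents that add atoms: none
Why: The bromoborane binds the lactone carbonyl, the hindered amine removes a C14 proton (soft enolisation), and the O-boron ketene acetal 25 undergoes a concerted [3,3] shift through a chair in which C14 bonds to C1 while C16–O breaks and the alkene moves to C15=C16. The closest known reaction type is the enantioselective Ireland–Claisen rearrangement of allylic esters through chiral diazaborolidine boron enolates, which has been used for ring contraction of macrolactones to carbocycles. The 14-membered ring is closed by ring contraction: the six-atom chair lies inside the 18-membered lactone, and C14–C1 bond formation puts C15, C16, the oxygen and the carboxyl carbon outside the ring. C1 is set by the C2-symmetric sulfonamide groups on boron, which leave one enolate face open to the allyl unit; C14 is set relative to C1 by the enolate geometry (C13 cis to O–B, expected with a hindered amine in CH2Cl2) and the E C1=C15 alkene, both ring branches pseudo-equatorial, which gives the trans acid, and C14 is erased in step 18, so its epimer would serve as well. The step needs enantioface selectivity and a chair in preference to a boat; these are served by the E C1=C15 geometry (C2 equatorial), the single enolisable position and the flexible, achiral large ring.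

Step 18
Reactants: 27 (1S,14S)-4-[(tert-butyldimethylsilyloxy)methyl]-8,12-dimethyl-1-(6-methylhepta-1,5-dien-2-yl)cyclotetradeca-3,7,11-triene-14-carboxylic acid
Product: 29 tert-butyldimethylsilyl ether of the target (C1 R), via thiohydroxamate ester 28 (not isolated)
Conditions: N-hydroxypyridine-2-thione, DCC, DMAP (cat.), CH2Cl2, rt, dark; then t-BuSH (excess), hν (tungsten lamp), 0 °C to rt
Reagents that add atoms: none
Why: Barton radical decarboxylation: the thiohydroxamate ester fragments under visible light to the secondary C14 radical, which excess thiol should reduce faster than 3-exo closure onto C15=C16 or transannular addition; C1 is not involved and keeps its configuration (the descriptor changes to R only because C14 loses the carboxyl).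

Step 19
Reactants: 29 tert-butyldimethylsilyl ether of the target
Product: 30 target alcohol CNP0217603.1
Conditions: Bu4NF, THF, 0 °C to rt
Reagents that add atoms: none
Why: Fluoride-mediated desilylation cleaves the primary silyl ether under nearly neutral conditions that leave the skipped triene, the 1,1-disubstituted alkene and the C1 centre unchanged.

**Compound list**

1 | neryl acetate, (2Z)-3,7-dimethylocta-2,6-dien-1-yl acetate | CC(C)=CCC/C(C)=C\COC(C)=O | starting material
2 | (2Z,6E)-8-hydroxy-3,7-dimethylocta-2,6-dien-1-yl acetate | CC(=O)OC/C=C(C)\CC/C=C(C)/CO | intermediate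
3 | (2Z,6E)-8-bromo-3,7-dimethylocta-2,6-dien-1-yl acetate | CC(=O)OC/C=C(C)\CC/C=C(C)/CBr | intermediate
4 | methyl (4E,8Z)-10-acetoxy-4,8-dimethyldeca-4,8-dienoate | CC(=O)OC/C=C(C)\CC/C=C(C)/CCC(=O)OC | intermediate
5 | methyl (4E,8Z)-10-hydroxy-4,8-dimethyldeca-4,8-dienoate | OC/C=C(C)\CC/C=C(C)/CCC(=O)OC | intermediate
6 | methyl (4E,8Z)-4,8-dimethyl-10-oxodeca-4,8-dienoate | O=C/C=C(C)\CC/C=C(C)/CCC(=O)OC | intermediate
7 | methyl (4E,8Z)-4,8-dimethylundeca-4,8,10-trienoate | C=C/C=C(C)\CC/C=C(C)/CCC(=O)OC | intermediate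
8 | but-2-yne-1,4-diol | OCC#CCO | starting material
9 | 4-[(tert-butyldimethylsilyl)oxy]but-2-yn-1-ol | OCC#CCO[Si](C)(C)C(C)(C)C | intermediate
10 | sodium cyclic alkenylaluminate (Al bound to the C2 oxygen and to C4, two 2-methoxyethoxy ligands) | [Na+].COCCO[Al-]1(OCCOC)OCC=C1CO[Si](C)(C)C(C)(C)C | intermediate
11 | (Z)-4-[(tert-butyldimethylsilyl)oxy]-3-iodobut-2-en-1-ol | OC/C=C(\I)CO[Si](C)(C)C(C)(C)C | intermediate
12 | B-alkyl-9-BBN from 7 (boron on C5) | COC(=O)CC/C(C)=C/CC/C(C)=C\CCB1C2CCCC1CCC2 | intermediate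
13 | methyl (4E,8Z,12E)-12-[(tert-butyldimethylsilyloxy)methyl]-14-hydroxy-4,8-dimethyltetradeca-4,8,12-trienoate | OC/C=C(/CO[Si](C)(C)C(C)(C)C)CC/C=C(C)\CC/C=C(C)/CCC(=O)OC | intermediate
14 | methyl (4E,8Z,12E)-14-bromo-12-[(tert-butyldimethylsilyloxy)methyl]-4,8-dimethyltetradeca-4,8,12-trienoate | BrC/C=C(/CO[Si](C)(C)C(C)(C)C)CC/C=C(C)\CC/C=C(C)/CCC(=O)OC | intermediate
15 | prop-2-yn-1-ol (propargyl alcohol) | C#CCO | starting material
16 | methyl (4E,8Z,12E)-12-[(tert-butyldimethylsilyloxy)methyl]-17-hydroxy-4,8-dimethylheptadeca-4,8,12-trien-15-ynoate | OCC#CC/C=C(/CO[Si](C)(C)C(C)(C)C)CC/C=C(C)\CC/C=C(C)/CCC(=O)OC | intermediate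
17 | methyl (4E,8Z,12E,15Z)-12-[(tert-butyldimethylsilyloxy)methyl]-17-hydroxy-4,8-dimethyl-16-(tributylstannyl)heptadeca-4,8,12,15-tetraenoate | OC/C(=C/C/C=C(/CO[Si](C)(C)C(C)(C)C)CC/C=C(C)\CC/C=C(C)/CCC(=O)OC)[Sn](CCCC)(CCCC)CCCC | intermediate
18 | methyl (4E,8Z,12E,15Z)-12-[(tert-butyldimethylsilyloxy)methyl]-17-hydroxy-16-iodo-4,8-dimethylheptadeca-4,8,12,15-tetraenoate | OC/C(I)=C/C/C=C(/CO[Si](C)(C)C(C)(C)C)CC/C=C(C)\CC/C=C(C)/CCC(=O)OC | intermediate
19 | 5-bromo-2-methylpent-2-ene | CC(C)=CCCBr | starting material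
20 | (4-methylpent-3-en-1-yl)zinc bromide | CC(C)=CCC[Zn]Br | intermediate
21 | methyl (4E,8Z,12E,15E)-12-[(tert-butyldimethylsilyloxy)methyl]-16-(hydroxymethyl)-4,8,20-trimethylhenicosa-4,8,12,15,19-pentaenoate | OC/C(CCC=C(C)C)=C/C/C=C(/CO[Si](C)(C)C(C)(C)C)CC/C=C(C)\CC/C=C(C)/CCC(=O)OC | intermediate
22 | seco acid, (4E,8Z,12E,15E)-12-[(tert-butyldimethylsilyloxy)methyl]-16-(hydroxymethyl)-4,8,20-trimethylhenicosa-4,8,12,15,19-pentaenoic acid | OC/C(CCC=C(C)C)=C/C/C=C(/CO[Si](C)(C)C(C)(C)C)CC/C=C(C)\CC/C=C(C)/CCC(=O)O | intermediate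
23 | mixed anhydride of 22 with 2,4,6-trichlorobenzoic acid | OC/C(CCC=C(C)C)=C/C/C=C(/CO[Si](C)(C)C(C)(C)C)CC/C=C(C)\CC/C=C(C)/CCC(=O)OC(=O)c1c(Cl)cc(Cl)cc1Cl | intermediate
24 | achiral 18-membered lactone, (5E,9Z,13E,16E)-13-[(tert-butyldimethylsilyloxy)methyl]-5,9-dimethyl-17-(4-methylpent-3-en-1-yl)oxacyclooctadeca-5,9,13,16-tetraen-2-one | O=C1CC/C(C)=C/CC/C(C)=C\CC/C(CO[Si](C)(C)C(C)(C)C)=C\C/C=C(\CCC=C(C)C)CO1 | intermediate
25 | O-boron ketene acetal of 24 (C13 cis to O–B) carrying the (4S,5S)-1,3-bis[3,5-bis(trifluoromethyl)phenylsulfonyl]-4,5-diphenyl-1,3,2-diazaborolidin-2-yl group | FC(F)(F)c1cc(cc(c1)C(F)(F)F)S(=O)(=O)N1[C@@H](c2ccccc2)[C@H](c2ccccc2)N(S(=O)(=O)c2cc(cc(c2)C(F)(F)F)C(F)(F)F)B1O/C1=C\C/C(C)=C/CC/C(C)=C\CC/C(CO[Si](C)(C)C(C)(C)C)=C\C/C=C(\CCC=C(C)C)CO1 | intermediate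
26 | acyloxyborane of acid 27 with the same diazaborolidinyl group | C=C(CCC=C(C)C)[C@H]1C/C=C(/CO[Si](C)(C)C(C)(C)C)CC/C=C(/C)CC/C=C(\C)C[C@@H]1C(=O)OB1N(S(=O)(=O)c2cc(cc(c2)C(F)(F)F)C(F)(F)F)[C@@H](c2ccccc2)[C@H](c2ccccc2)N1S(=O)(=O)c1cc(cc(c1)C(F)(F)F)C(F)(F)F | intermediate
27 | (1S,14S)-acid: 14-membered (3E,7Z,11E)-triene with CO2H on C14 trans to the 6-methylhepta-1,5-dien-2-yl group on C1, CH2OSi(t-Bu)Me2 on C4, methyls on C8 and C12 | C=C(CCC=C(C)C)[C@H]1C/C=C(/CO[Si](C)(C)C(C)(C)C)CC/C=C(/C)CC/C=C(\C)C[C@@H]1C(=O)O | intermediate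
28 | N-acyloxypyridine-2-thione (Barton ester) of 27 | C=C(CCC=C(C)C)[C@H]1C/C=C(/CO[Si](C)(C)C(C)(C)C)CC/C=C(/C)CC/C=C(\C)C[C@@H]1C(=O)ON1C=CC=CC1=S | intermediate
29 | tert-butyldimethylsilyl ether of the target, C1 R | C=C(CCC=C(C)C)[C@H]1C/C=C(/CO[Si](C)(C)C(C)(C)C)CC/C=C(/C)CC/C=C(\C)CC1 | intermediate
30 | target CNP0217603.1: (R)-configured 14-membered (3E,7Z,11E)-triene with CH2OH on C4, methyls on C8 and C12, 6-methylhepta-1,5-dien-2-yl on C1 | C=C(CCC=C(C)C)[C@H]1C/C=C(/CO)CC/C=C(/C)CC/C=C(\C)CC1 | target

**Step count and risks**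

Total steps: 19. Longest linear sequence: 17 steps (steps 1–6 and 9–19).

Steps most likely to fail:

1. Step 17. The large-ring lactone may enolise slowly or incompletely. Enantioface selectivity may erode if the macrocycle forces a boat-like transition state. The bromoborane may attack the silyl ether as a Lewis acid. The fallback sets out from 24 and comes back at 27; it runs the ring contraction without a chiral reagent and resolves the acid. Lactone 24 is treated with KN(SiMe3)2 and Me3SiCl–Et3N in THF at −78 °C to give the trimethylsilyl ketene acetal F1. On warming in toluene F1 undergoes the Ireland–Claisen shift to the trimethylsilyl ester F2, and aqueous work-up gives the racemic acid F3. Its mixed pivalic anhydride (t-BuCOCl, Et3N) acylates lithiated (S)-4-benzyloxazolidin-2-one. The diastereomeric imides are separated by chromatography, and the imide F4 of the (1S,14S)-acid is cleaved with LiOH–H2O2 to give 27.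

2. Step 12. The ruthenium catalyst may stall or lose regiocontrol if the C3=C4 alkene of the skipped enyne binds the metal, and the allylic stannane may protodestannylate on handling. The fallback sets out from 14 and comes back at 21; it builds the C1=C15 alkene as a separate alkenyl partner and leaves out 15 to 18. Bromide 19 and Mg give (4-methylpent-3-en-1-yl)magnesium bromide F5, which CuBr·SMe2 converts into the alkylcopper. This adds syn across trimethyl(prop-2-yn-1-yloxy)silane in THF (carbocupration, copper on the terminal carbon cis to the new chain). Iodine, then a mild acid work-up that removes the trimethylsilyl group, gives (E)-3-iodo-2-(4-methylpent-3-en-1-yl)prop-2-en-1-ol F6. Deprotonation with n-BuLi, iodine–lithium exchange with t-BuLi and addition of ZnBr2 give the alkenylzinc alkoxide F7. F7 couples with 14 under Pd(PPh3)4 (Negishi alkenyl–allyl coupling with retention at both alkenes) to give 21.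

3. Step 18. The C14 radical may close 3-exo onto C15=C16 and reopen (a 1,2-vinyl shift), or add across the ring, before hydrogen transfer; the hindered acid may also acylate the thione slowly. The fallback sets out from 27 and comes back at 29; it removes the carbon by a non-radical organometallic path. LiAlH4 in Et2O at 0 °C reduces the acid to the primary alcohol F8. Dess–Martin periodinane buffered with NaHCO3 gives the aldehyde F9. Stoichiometric RhCl(PPh3)3 in toluene at reflux removes the formyl group with retention (Tsuji–Wilkinson decarbonylation) to give 29.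

Further compounds
F1 | step 17 | trimethylsilyl ketene acetal of lactone 24 | C[Si](C)(C)OC1=CC/C(C)=C/CC/C(C)=C\CC/C(CO[Si](C)(C)C(C)(C)C)=C\C/C=C(\CCC=C(C)C)CO1
F2 | step 17 | trimethylsilyl ester of the racemic ring-contracted acid | C=C(CCC=C(C)C)C1C/C=C(/CO[Si](C)(C)C(C)(C)C)CC/C=C(/C)CC/C=C(\C)CC1C(=O)O[Si](C)(C)C
F3 | step 17 | racemic ring-contracted acid | C=C(CCC=C(C)C)C1C/C=C(/CO[Si](C)(C)C(C)(C)C)CC/C=C(/C)CC/C=C(\C)CC1C(=O)O
F4 | step 17 | N-acyl (S)-4-benzyloxazolidin-2-one of the (1S,14S)-acid | C=C(CCC=C(C)C)[C@H]1C/C=C(/CO[Si](C)(C)C(C)(C)C)CC/C=C(/C)CC/C=C(\C)C[C@@H]1C(=O)N1[C@@H](Cc2ccccc2)COC1=O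
F5 | step 12 | (4-methylpent-3-en-1-yl)magnesium bromide | CC(C)=CCC[Mg]Br
F6 | step 12 | (E)-3-iodo-2-(4-methylpent-3-en-1-yl)prop-2-en-1-ol | OC/C(CCC=C(C)C)=C/I
F7 | step 12 | alkenylzinc bromide of F6 as its lithium alkoxide | [Li+].[O-]C/C(CCC=C(C)C)=C/[Zn]Br
F8 | step 18 | primary alcohol from reduction of 27 (CH2OH on C14) | C=C(CCC=C(C)C)[C@H]1C/C=C(/CO[Si](C)(C)C(C)(C)C)CC/C=C(/C)CC/C=C(\C)C[C@@H]1CO
F9 | step 18 | aldehyde from F8 (CHO on C14) | C=C(CCC=C(C)C)[C@H]1C/C=C(/CO[Si](C)(C)C(C)(C)C)CC/C=C(/C)CC/C=C(\C)C[C@@H]1C=O
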